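## Analysis of the target

Labdane numbering is used for the target and every intermediate: ring A is C1–C5 plus C10, ring B is C5–C10, C11–C15 with the C16 methyl form the chain on C9, C17 is the methylene carbon on C8, C18 and C19 are the methyl and ester carbons on C4, and C20 is the angular methyl on C10. The target is a trans-fused decalin with two quaternary carbons (C4 and C10), an equatorial acetoxy group at C1, an exocyclic C8=C17 alkene and an (E)-3-methylpenta-2,4-dienyl chain on C9. Its five stereocentres are 1S,4R,5S,9R,10S. H5 is anti to C20, whereas the axial C19 ester, the equatorial C1 oxygen and the equatorial C11 all lie on the C20 face, so C19 and C20 are syn-diaxial and the C1 and C9 substituents flank C10 in a peri relationship. The sensitive groups are the 1,1-disubstituted alkene (it migrates into the ring under acid), the conjugated diene (acid, oxidants, dienophiles) and the acetate, which cannot coexist with hydride or ylide reagents although the hindered C19 methyl ester can. The difficulty lies in the contiguous array C1–C10–C5–C4 with two quaternary members, in placing C11 equatorial on C9 next to quaternary C10, and in telling two methyl esters apart late in the route. The strategy rests on the C8–C9 bond of ring B. C8, the methylene-bearing carbon, can be a tertiary methyl carbinol, and C9 with its CH2 arm can be the β-carbon of a C9=C11 enoate held on C10, so ring B closes by a ketyl–olefin cyclisation that sets C9 and delivers C11–C12 as an ester arm.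

## Retrosynthetic reasoning

**27 to 25 (C1 oxygen).** The acetate is introduced last from alcohol 26, which comes from silyl ether 25. No skeletal bond is cut. An acetate would not survive the hydride and ylide steps that precede it, whereas a hindered silyl ether survives every step from ring A onward.

**25 to 23 (C14=C15 and C12=C13).** The diene is cut at both double bonds into enal 24 and then aldehyde 23. Each cut is a carbonyl olefination, and the stabilised ylide that makes C12=C13 controls its E geometry. The diene is built late so that this fragile unit meets no acid and no oxidant.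

**23 to 22 (C12 oxidation level).** The aldehyde is traced to the C12 methyl ester of 22. The forward step has to reduce the unhindered CH2CO2CH3 arm and leave the axial C19 ester on quaternary C4.

**22 to 20 (C8=C17).** The exocyclic alkene is traced to the tertiary carbinol 20 by loss of water. With the C8 hydroxyl equatorial, only the C17 methyl hydrogens can be antiperiplanar to C–O, so elimination should go to the methyl side.

**20 to 19 (C8–C9, the key cut).** Cutting C8–C9 opens ring B to the monocyclic keto enoate 19. This bond is chosen because both ends carry exactly the functions a reductive ketyl–olefin coupling needs and leaves. The cut removes the second ring and two stereocentres at once, and it leaves a ring A compound in which C9 and C11 are an ordinary E-enoate. The forward step must add the C8 ketyl 6-exo to C9 with C11 ending equatorial.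

**19 to 16 and 17 (C9=C11).** The enoate is cut by a Horner–Wadsworth–Emmons disconnection into aldehyde 16 and phosphonate 17, with the methyl ketone masked as the dioxolane 18 until after olefination. The aldehyde sits on quaternary C10 and cannot enolise.

**16 to 13 (C1 and C9 oxidation levels).** Aldehyde 16 comes from hydroxy aldehyde 15 by silylation, 15 from diol 14 by selective oxidation of the primary alcohol, and 14 from β-hydroxy ketone 13. The C9 hydroxyl of 13 directs the hydride to C1, so the C1 configuration is derived from C10.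

**13 to 8 (C10–C9 and C10–C20).** Hydrogenation relates 13 to enone 12, and the two C10 substituents are cut off in turn: C9 (12 from 10) and C20 (10 from 8). The order is fixed, because the second electrophile enters anti to the C5 chain and C9 must be trans to C6. The C2=C3 double bond of the enone is kept through these steps because it makes C10 the only enolisable carbon.

**8 to 4 and 6 (C5–C6).** The chain is cut off at C5, leaving the prochiral dienone 4 and the Grignard reagent 6, made from bromide 5. One catalytic conjugate addition desymmetrises 4, sets C5 absolutely and turns the existing quaternary C4 into a stereocentre. The Grignard reagent is used directly, so each equivalent of bromide 5 delivers its chain.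

**4 to 1.** The C1 carbonyl comes from oxidation of the doubly allylic CH2 of diene 3, and the C4–C18 bond from reductive methylation of methyl benzoate 1.

## Alternatives that were turned down

**Alternative 1:** The C5–C10 bond is cut across a ten-membered carbocycle. A Lewis acid would open the trisubstituted C1–C10 epoxide of cyclodecene A1 at C10 while the ring allylsilane attacks through C5. This transannular closure would give the trans-decalinol A2, with C20, the C1 hydroxyl and H5 in the target's relative configuration and C4 left as an exocyclic methylene.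
- For: three stereocentres (C1, C5, C10) and the ring fusion come from one stereospecific step fixed by the epoxide and alkene geometry of A1. That is a firmer basis than the reagent-controlled steps 4 and 8 of the chosen route.
- Against: A2 lacks both features that make the target hard. C4 is still trigonal, so its methyl/ester pair must be built afterwards. C9 is a bare CH2 next to quaternary C10, so C11 would have to be attached through a C8 ketone enolate, which forms preferentially toward C7. A1 also needs a medium-ring synthesis with defined E-alkene geometry and an enantioselective epoxidation.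
- Comparison: the chosen strategy sets the ring A stereocentres one at a time, but it places C9 with its two-carbon arm and the C8 oxygen in the ring-closing step and needs no medium ring, so fewer operations follow ring closure.

**Alternative 2:** The C10–C20 bond is cut, and the angular methyl is delivered from the C1 oxygen. The (bromomethyl)dimethylsilyl ether A3 of an octalin with a C5=C10 double bond would cyclise 5-exo onto C10 under a tin hydride chain carrier. Hydrogen-atom transfer to the tertiary C5 radical would give siloxane A4, and protodesilylation would then reveal C20 and the C1 alcohol.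
- For: the five-membered siloxane can only be cis-fused, so the C1 oxygen and C20 are cis by construction. On this point it is stronger than the chosen route, which relies on a directed hydride reduction (step 8).
- Against: the ring fusion depends on the face of hydrogen transfer at a radical flanked by quaternary C4, which nothing in A3 controls firmly. A3 already needs the C4 stereocentre, a tetrasubstituted alkene and an enantiopure allylic alcohol. Cleaving an unactivated CH2–Si bond is forcing. Ring B of A4 carries only a ketal at C8, so the C9 chain must still be introduced on the hindered side of a C8 ketone.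
- Comparison: the chosen strategy gives up the built-in C1/C20 relationship. In its place it makes C10 quaternary by two enolate alkylations of predictable course and installs the C9 substituent during ring closure.

**Alternative 3:** Ring A is cut at C3–C4 and C5–C10 by a [4+2] disconnection. Heating the (5S)-menthyloxy butenolide A5 (C19, C4 with its methyl, C5 and C6) with the Z-silyloxydiene A6 would give the cis-fused lactone acetal A7, the diene adding anti to the menthyloxy group.
- For: C4 and C5 are set absolutely by a cheap auxiliary, and the lactone ring forces C19 and C6 to be cis. This is exactly the relationship the chosen route must win through facial selectivity in step 4, so here the alternative is the safer one.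
- Against: A5 is a trisubstituted and sluggish dienophile. C10 in A7 is only a methine that must later be made quaternary, yet the silyl enol ether of A7 points toward C2, not C10. C6 is locked at the aldehyde level in a menthyl acetal and needs a three-carbon extension. Ring B is not addressed, so a closure like that of the chosen route would still be needed.
- Comparison: the chosen strategy reaches the complete ring-closure precursor in fewer operations, because the conjugate addition brings in C6–C8 and C17 in one piece and the remaining enone directs both alkylations to C10.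

Key step: step 13

Assumption: one enantiomer of the ferrocenyl diphosphine in step 4 is taken to give the 5S configuration of 8, by analogy with the enantioselectivity of this ligand class on cyclohex-2-enone; the sense of induction is to be established on the first run.

## Route

Step 1
Reactants: 1 methyl benzoate
Product: 3 methyl 1-methylcyclohexa-2,5-diene-1-carboxylate, via lithium ester enolate 2 (not isolated)
Conditions: Li (2.2 equiv), NH3(l)/THF, t-BuOH (1.0 equiv), −78 °C; then MeI (3 equiv), −78 °C → rt
Reagents that add atoms: iodomethane, CI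
Why: Birch reductive alkylation: two-electron reduction with one protonation at the para carbon gives the cross-conjugated ester enolate 2, which is C-methylated at the ipso carbon; the new quaternary carbon blocks rearomatisation.

Step 2
Reactants: 3 methyl 1-methylcyclohexa-2,5-diene-1-carboxylate
Product: 4 methyl 1-methyl-4-oxocyclohexa-2,5-diene-1-carboxylate
Conditions: CrO3 (0.1 equiv), t-BuOOH (5 equiv), CH2Cl2, rt
Reagents that add atoms: tert-butyl hydroperoxide, CC(C)(C)OO
Why: Chromium-catalysed allylic oxidation with a hydroperoxide: the doubly allylic CH2 is the only activated C–H position, and the quaternary carbon prevents the cross-conjugated dienone from tautomerising to a phenol.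

Step 3
Reactants: 5 2-(2-bromoethyl)-2-methyl-1,3-dioxolane
Product: 6 [2-(2-methyl-1,3-dioxolan-2-yl)ethyl]magnesium bromide
Conditions: Mg turnings (1.5 equiv), I2 (cat.), Et2O, 20–25 °C; titrated and used at once as an ethereal solution
Reagents that add atoms: magnesium, [Mg]
Why: Grignard formation by insertion of magnesium into the primary C–Br bond; the ketal is inert to the reagent, and the temperature is held at or below 25 °C because this Grignard reagent slowly cyclises onto its own ketal carbon when warmed.

Step 4
Reactants: 4 methyl 1-methyl-4-oxocyclohexa-2,5-diene-1-carboxylate; 6 [2-(2-methyl-1,3-dioxolan-2-yl)ethyl]magnesium bromide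
Product: 8 methyl (1S,6S)-1-methyl-6-[2-(2-methyl-1,3-dioxolan-2-yl)ethyl]-4-oxocyclohex-2-ene-1-carboxylate, via bromomagnesium dienolate 7 (not isolated)
Conditions: CuBr·SMe2 (5 mol%), 1-[2-(diphenylphosphino)ferrocenyl]ethyldicyclohexylphosphine (Josiphos, 6 mol%, enantiomer chosen for the required C5 configuration), t-BuOMe, −75 °C; 6 (1.2 equiv in Et2O) added over 2 h; aq NH4Cl
Reagents that add atoms: none
Why: Copper-catalysed enantioselective conjugate addition of a Grignard reagent to a cyclic enone, here desymmetrising a 4,4-disubstituted cyclohexa-2,5-dienone: the chiral copper–diphosphine complex selects one enantiotopic enone arm and sets C5, and the alkyl group should enter on the face of the flat ester, anti to the methyl group, which fixes C4 relative to C5. Slow addition at low temperature keeps the uncatalysed 1,2-addition down, and the magnesium dienolate 7 is not an acceptor, so a second addition cannot occur.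

Step 5
Reactants: 8 methyl (1S,6S)-1-methyl-6-[2-(2-methyl-1,3-dioxolan-2-yl)ethyl]-4-oxocyclohex-2-ene-1-carboxylate
Product: 10 methyl (1R,5S,6S)-1,5-dimethyl-6-[2-(2-methyl-1,3-dioxolan-2-yl)ethyl]-4-oxocyclohex-2-ene-1-carboxylate, via lithium dienolate 9 (not isolated)
Conditions: LiN(i-Pr)2 (1.1 equiv), THF, −78 °C; MeI (3 equiv), −78 → −20 °C
Reagents that add atoms: iodomethane, CI
Why: Kinetic α′-deprotonation of the enone (C2 is vinylic and C4 quaternary, so C10 is the only enolisable carbon) and C-methylation of the cross-conjugated dienolate. The methyl group should enter trans to the C5 chain, but this centre is re-enolised in step 6, so its configuration does not matter.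

Step 6
Reactants: 10 methyl (1R,5S,6S)-1,5-dimethyl-6-[2-(2-methyl-1,3-dioxolan-2-yl)ethyl]-4-oxocyclohex-2-ene-1-carboxylate
Product: 12 methyl (1R,5R,6S)-5-(hydroxymethyl)-1,5-dimethyl-6-[2-(2-methyl-1,3-dioxolan-2-yl)ethyl]-4-oxocyclohex-2-ene-1-carboxylate, via lithium dienolate 11 (not isolated)
Conditions: LiN(i-Pr)2 (1.3 equiv), THF, −78 → −30 °C; CH2O (gas, from cracked paraformaldehyde), −78 °C; AcOH, −78 °C
Reagents that add atoms: formaldehyde, C=O
Why: Aldol addition of the tetrasubstituted lithium dienolate to monomeric formaldehyde; the electrophile approaches C10 anti to the C5 side chain, so C9 ends trans to C6 and C20 cis to it, which is the C10 configuration of the target. The cold acidic quench prevents retro-aldol cleavage.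

Step 7
Reactants: 12 methyl (1R,5R,6S)-5-(hydroxymethyl)-1,5-dimethyl-6-[2-(2-methyl-1,3-dioxolan-2-yl)ethyl]-4-oxocyclohex-2-ene-1-carboxylate
Product: 13 methyl (1R,2S,3R)-3-(hydroxymethyl)-1,3-dimethyl-2-[2-(2-methyl-1,3-dioxolan-2-yl)ethyl]-4-oxocyclohexane-1-carboxylate
Conditions: H2 (1 atm), 10% Pd/C, EtOAc, rt
Reagents that add atoms: none
Why: Heterogeneous hydrogenation of the disubstituted enone double bond; no stereocentre is formed, and the β-hydroxy ketone has no hydrogen on C10 and so cannot dehydrate.

Step 8
Reactants: 13 methyl (1R,2S,3R)-3-(hydroxymethyl)-1,3-dimethyl-2-[2-(2-methyl-1,3-dioxolan-2-yl)ethyl]-4-oxocyclohexane-1-carboxylate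
Product: 14 methyl (1R,2S,3R,4S)-4-hydroxy-3-(hydroxymethyl)-1,3-dimethyl-2-[2-(2-methyl-1,3-dioxolan-2-yl)ethyl]cyclohexane-1-carboxylate
Conditions: Me4NBH(OAc)3 (5 equiv), MeCN/AcOH (1:1), −20 °C → rt; aq KNaC4H4O6 (potassium sodium tartrate)
Reagents that add atoms: none
Why: Evans–Saksena reduction: the C9 hydroxyl exchanges onto boron and hydride is delivered intramolecularly to the carbonyl face that carries the CH2O arm, which places the new C1 hydroxyl anti to C9 and cis to C20. Axial attack on the chair with C20 axial leads to the same equatorial alcohol, so both controls agree.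

Step 9
Reactants: 14 methyl (1R,2S,3R,4S)-4-hydroxy-3-(hydroxymethyl)-1,3-dimethyl-2-[2-(2-methyl-1,3-dioxolan-2-yl)ethyl]cyclohexane-1-carboxylate
Product: 15 methyl (1R,2S,3S,4S)-3-formyl-4-hydroxy-1,3-dimethyl-2-[2-(2-methyl-1,3-dioxolan-2-yl)ethyl]cyclohexane-1-carboxylate
Conditions: TEMPO (0.2 equiv), PhI(OAc)2 (1.2 equiv), CH2Cl2, rt
Reagents that add atoms: none
Why: Oxoammonium (TEMPO) oxidation is selective for the primary alcohol over the hindered secondary C1 alcohol. The aldehyde has no α-hydrogen, so it can neither epimerise nor eliminate, and no base is present to trigger retro-aldol cleavage.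

Step 10
Reactants: 15 methyl (1R,2S,3S,4S)-3-formyl-4-hydroxy-1,3-dimethyl-2-[2-(2-methyl-1,3-dioxolan-2-yl)ethyl]cyclohexane-1-carboxylate
Product: 16 methyl (1R,2S,3S,4S)-4-[(tert-butyldimethylsilyl)oxy]-3-formyl-1,3-dimethyl-2-[2-(2-methyl-1,3-dioxolan-2-yl)ethyl]cyclohexane-1-carboxylate
Conditions: TBSOTf (1.5 equiv), 2,6-lutidine (3 equiv), CH2Cl2, −78 → 0 °C
Reagents that add atoms: tert-butyldimethylsilyl trifluoromethanesulfonate, CC(C)(C)[Si](C)(C)OS(=O)(=O)C(F)(F)F
Why: Silylation of a hindered secondary alcohol with a silyl triflate and a non-nucleophilic base; the non-enolisable aldehyde is inert, and the alcohol is capped before any basic step so that retro-aldol fragmentation is excluded.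

Step 11
Reactants: 16 methyl (1R,2S,3S,4S)-4-[(tert-butyldimethylsilyl)oxy]-3-formyl-1,3-dimethyl-2-[2-(2-methyl-1,3-dioxolan-2-yl)ethyl]cyclohexane-1-carboxylate; 17 trimethyl phosphonoacetate
Product: 18 methyl (1R,2S,3S,4S)-4-[(tert-butyldimethylsilyl)oxy]-3-[(1E)-3-methoxy-3-oxoprop-1-en-1-yl]-1,3-dimethyl-2-[2-(2-methyl-1,3-dioxolan-2-yl)ethyl]cyclohexane-1-carboxylate
Conditions: NaH (1.5 equiv), THF, 0 → 40 °C
Reagents that add atoms: none
Why: Horner–Wadsworth–Emmons olefination with a stabilised phosphonate anion gives the E-enoate; the aldehyde cannot enolise, so the hindered addition can be driven by time and mild warming.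

Step 12
Reactants: 18 methyl (1R,2S,3S,4S)-4-[(tert-butyldimethylsilyl)oxy]-3-[(1E)-3-methoxy-3-oxoprop-1-en-1-yl]-1,3-dimethyl-2-[2-(2-methyl-1,3-dioxolan-2-yl)ethyl]cyclohexane-1-carboxylate
Product: 19 methyl (1R,2S,3S,4S)-4-[(tert-butyldimethylsilyl)oxy]-3-[(1E)-3-methoxy-3-oxoprop-1-en-1-yl]-1,3-dimethyl-2-(3-oxobutyl)cyclohexane-1-carboxylate
Conditions: PPTS (0.2 equiv), acetone/H2O (9:1), 55 °C
Reagents that add atoms: water, O
Why: Acid-catalysed ketal hydrolysis under conditions that leave the hindered secondary silyl ether, both esters and the enoate untouched.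

Step 13
Reactants: 19 methyl (1R,2S,3S,4S)-4-[(tert-butyldimethylsilyl)oxy]-3-[(1E)-3-methoxy-3-oxoprop-1-en-1-yl]-1,3-dimethyl-2-(3-oxobutyl)cyclohexane-1-carboxylate
Product: 20 methyl (1R,4S,4aR,5S,6S,8aS)-4-[(tert-butyldimethylsilyl)oxy]-6-hydroxy-5-(2-methoxy-2-oxoethyl)-1,4a,6-trimethyldecahydronaphthalene-1-carboxylate
Conditions: SmI2 (2.5 equiv, 0.1 M in THF), HMPA (10 equiv), t-BuOH (2 equiv), THF, −78 °C; aq NH4Cl at −78 °C
Reagents that add atoms: none
Why: Electron transfer from SmI2 to the unhindered C8 methyl ketone gives a samarium-bound ketyl radical that adds to C9, the β-carbon of the E-enoate; the resulting C11 radical α to the ester is reduced by a second equivalent to a samarium enolate, which t-BuOH protonates to the CH2CO2CH3 arm. The closest known reaction type is the SmI2-mediated ketone–enoate (ketyl–olefin) reductive cyclisation that gives 2-(alkoxycarbonylmethyl)cycloalkanols. Ring B closes in 6-exo-trig mode through a chair-like transition state fused to the ring A chair, with the C5 tether and the C10 enoate equatorial and C20 axial, so the trans ring fusion is already fixed by C5 and C10. C9 is controlled by the enoate terminus C11 taking the pseudo-equatorial position of this chair, clear of the axial hydrogens at C1, C5 and C7, which puts C11 cis to C20. C8 is controlled by the bulky solvated O–Sm group taking the pseudo-equatorial site, away from the enoate π system and from C20, which leaves the C17 methyl axial and the hydroxyl trans to the C11 arm. The step needs reduction at the ketone in the presence of the enoate and two saturated esters, cyclisation faster than reduction of the ketyl to a secondary alcohol, and no lactonisation of the γ-hydroxy ester; the Lewis basic methyl ketone, the six-membered reach of the acceptor and the quench at −78 °C are what secure these. Only the C9 configuration is carried into the target, since C8 becomes trigonal in step 14.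

Step 14
Reactants: 20 methyl (1R,4S,4aR,5S,6S,8aS)-4-[(tert-butyldimethylsilyl)oxy]-6-hydroxy-5-(2-methoxy-2-oxoethyl)-1,4a,6-trimethyldecahydronaphthalene-1-carboxylate
Product: 22 methyl (1R,4S,4aS,5R,8aS)-4-[(tert-butyldimethylsilyl)oxy]-5-(2-methoxy-2-oxoethyl)-1,4a-dimethyl-6-methylidenedecahydronaphthalene-1-carboxylate, via chlorosulfite ester 21 (not isolated)
Conditions: SOCl2 (3 equiv), pyridine (10 equiv), CH2Cl2, −78 → −40 °C
Reagents that add atoms: none
Why: Base-mediated anti elimination from the chlorosulfite of an equatorial tertiary alcohol: no ring C–H bond is antiperiplanar to the equatorial C8–O bond, only the C17 methyl hydrogens are, so the exocyclic alkene should predominate over the endocyclic isomers toward C7 and C9.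

Step 15
Reactants: 22 methyl (1R,4S,4aS,5R,8aS)-4-[(tert-butyldimethylsilyl)oxy]-5-(2-methoxy-2-oxoethyl)-1,4a-dimethyl-6-methylidenedecahydronaphthalene-1-carboxylate
Product: 23 methyl (1R,4S,4aS,5R,8aS)-4-[(tert-butyldimethylsilyl)oxy]-1,4a-dimethyl-6-methylidene-5-(2-oxoethyl)decahydronaphthalene-1-carboxylate
Conditions: i-Bu2AlH (1.1 equiv), CH2Cl2, −78 °C; MeOH, then aq KNaC4H4O6
Reagents that add atoms: none
Why: Partial reduction of an ester to the aldehyde through an aluminium hemiacetal that is stable at −78 °C; the C19 ester on quaternary C4, axial and syn to C20, is far more hindered than the primary CH2CO2CH3 arm.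

Step 16
Reactants: 23 methyl (1R,4S,4aS,5R,8aS)-4-[(tert-butyldimethylsilyl)oxy]-1,4a-dimethyl-6-methylidene-5-(2-oxoethyl)decahydronaphthalene-1-carboxylate
Product: 24 methyl (1R,4S,4aS,5R,8aS)-4-[(tert-butyldimethylsilyl)oxy]-1,4a-dimethyl-5-[(2E)-3-methyl-4-oxobut-2-en-1-yl]-6-methylidenedecahydronaphthalene-1-carboxylate
Conditions: Ph3P=C(CH3)CHO (1.5 equiv), toluene, 90 °C
Reagents that add atoms: 2-(triphenylphosphoranylidene)propanal, CC(C=O)=P(c1ccccc1)(c1ccccc1)c1ccccc1
Why: Wittig olefination with a stabilised formyl ylide gives the trisubstituted E-enal; the neutral conditions leave the exocyclic alkene and the aldehyde α-CH2 untouched.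

Step 17
Reactants: 24 methyl (1R,4S,4aS,5R,8aS)-4-[(tert-butyldimethylsilyl)oxy]-1,4a-dimethyl-5-[(2E)-3-methyl-4-oxobut-2-en-1-yl]-6-methylidenedecahydronaphthalene-1-carboxylate
Product: 25 methyl (1R,4S,4aS,5R,8aS)-4-[(tert-butyldimethylsilyl)oxy]-1,4a-dimethyl-6-methylidene-5-[(2E)-3-methylpenta-2,4-dien-1-yl]decahydronaphthalene-1-carboxylate
Conditions: Ph3PCH3Br (1.5 equiv), KOt-Bu (1.4 equiv), THF, 0 °C; then 24, 0 °C → rt
Reagents that add atoms: methyltriphenylphosphonium bromide, C[P+](c1ccccc1)(c1ccccc1)c1ccccc1.[Br-]
Why: Wittig methylenation of the enal carbonyl (1,2-addition of the non-stabilised ylide) completes the conjugated diene without touching the C12=C13 geometry; the hindered C19 ester should not react with the ylide at 0 °C.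

Step 18
Reactants: 25 methyl (1R,4S,4aS,5R,8aS)-4-[(tert-butyldimethylsilyl)oxy]-1,4a-dimethyl-6-methylidene-5-[(2E)-3-methylpenta-2,4-dien-1-yl]decahydronaphthalene-1-carboxylate
Product: 26 methyl (1R,4S,4aS,5R,8aS)-4-hydroxy-1,4a-dimethyl-6-methylidene-5-[(2E)-3-methylpenta-2,4-dien-1-yl]decahydronaphthalene-1-carboxylate
Conditions: Bu4NF (3 equiv), THF, 50 °C
Reagents that add atoms: none
Why: Fluoride-induced cleavage of the silyl ether; non-acidic conditions are chosen because acid would isomerise the exocyclic alkene and the diene.

Step 19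
Reactants: 26 methyl (1R,4S,4aS,5R,8aS)-4-hydroxy-1,4a-dimethyl-6-methylidene-5-[(2E)-3-methylpenta-2,4-dien-1-yl]decahydronaphthalene-1-carboxylate
Product: 27 methyl (1R,4S,4aS,5R,8aS)-4-(acetyloxy)-1,4a-dimethyl-6-methylidene-5-[(2E)-3-methylpenta-2,4-dien-1-yl]decahydronaphthalene-1-carboxylate
Conditions: Ac2O (3 equiv), DMAP (0.2 equiv), pyridine, rt
Reagents that add atoms: acetic anhydride, CC(=O)OC(C)=O
Why: Nucleophile-catalysed acylation of the equatorial secondary alcohol; no stereocentre is touched and the product is the target.

## Compound list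

1 | methyl benzoate | COC(=O)c1ccccc1 | starting material
2 | lithium enolate of methyl cyclohexa-2,5-diene-1-carboxylate | COC(O[Li])=C1C=CCC=C1 | intermediate
3 | methyl 1-methylcyclohexa-2,5-diene-1-carboxylate | COC(=O)C1(C)C=CCC=C1 | intermediate
4 | methyl 1-methyl-4-oxocyclohexa-2,5-diene-1-carboxylate | COC(=O)C1(C)C=CC(=O)C=C1 | intermediate
5 | 2-(2-bromoethyl)-2-methyl-1,3-dioxolane | CC1(CCBr)OCCO1 | starting material
6 | [2-(2-methyl-1,3-dioxolan-2-yl)ethyl]magnesium bromide | CC1(CC[Mg]Br)OCCO1 | intermediate
7 | bromomagnesium dienolate of 8 (O–MgBr on C1, C1=C10 and C2=C3 double bonds) | CC1(CC[C@H]2C=C(O[Mg]Br)C=C[C@@]2(C)C(=O)OC)OCCO1 | intermediate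
8 | methyl (1S,6S)-1-methyl-6-[2-(2-methyl-1,3-dioxolan-2-yl)ethyl]-4-oxocyclohex-2-ene-1-carboxylate | CC1(CC[C@H]2CC(=O)C=C[C@@]2(C)C(=O)OC)OCCO1 | intermediate
9 | lithium dienolate of 8 | CC1(CC[C@H]2C=C(O[Li])C=C[C@@]2(C)C(=O)OC)OCCO1 | intermediate
10 | methyl (1R,5S,6S)-1,5-dimethyl-6-[2-(2-methyl-1,3-dioxolan-2-yl)ethyl]-4-oxocyclohex-2-ene-1-carboxylate | CC1(CC[C@H]2[C@H](C)C(=O)C=C[C@@]2(C)C(=O)OC)OCCO1 | intermediate
11 | lithium dienolate of 10 | CC1(CC[C@H]2C(C)=C(O[Li])C=C[C@@]2(C)C(=O)OC)OCCO1 | intermediate
12 | methyl (1R,5R,6S)-5-(hydroxymethyl)-1,5-dimethyl-6-[2-(2-methyl-1,3-dioxolan-2-yl)ethyl]-4-oxocyclohex-2-ene-1-carboxylate | CC1(CC[C@H]2[C@](C)(CO)C(=O)C=C[C@@]2(C)C(=O)OC)OCCO1 | intermediate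
13 | methyl (1R,2S,3R)-3-(hydroxymethyl)-1,3-dimethyl-2-[2-(2-methyl-1,3-dioxolan-2-yl)ethyl]-4-oxocyclohexane-1-carboxylate | CC1(CC[C@H]2[C@](C)(CO)C(=O)CC[C@@]2(C)C(=O)OC)OCCO1 | intermediate
14 | methyl (1R,2S,3R,4S)-4-hydroxy-3-(hydroxymethyl)-1,3-dimethyl-2-[2-(2-methyl-1,3-dioxolan-2-yl)ethyl]cyclohexane-1-carboxylate | CC1(CC[C@H]2[C@](C)(CO)[C@@H](O)CC[C@@]2(C)C(=O)OC)OCCO1 | intermediate
15 | methyl (1R,2S,3S,4S)-3-formyl-4-hydroxy-1,3-dimethyl-2-[2-(2-methyl-1,3-dioxolan-2-yl)ethyl]cyclohexane-1-carboxylate | CC1(CC[C@H]2[C@](C)(C=O)[C@@H](O)CC[C@@]2(C)C(=O)OC)OCCO1 | intermediate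
16 | methyl (1R,2S,3S,4S)-4-[(tert-butyldimethylsilyl)oxy]-3-formyl-1,3-dimethyl-2-[2-(2-methyl-1,3-dioxolan-2-yl)ethyl]cyclohexane-1-carboxylate | CC1(CC[C@H]2[C@](C)(C=O)[C@@H](O[Si](C)(C)C(C)(C)C)CC[C@@]2(C)C(=O)OC)OCCO1 | intermediate
17 | trimethyl phosphonoacetate | COC(=O)CP(=O)(OC)OC | starting material
18 | methyl (1R,2S,3S,4S)-4-[(tert-butyldimethylsilyl)oxy]-3-[(1E)-3-methoxy-3-oxoprop-1-en-1-yl]-1,3-dimethyl-2-[2-(2-methyl-1,3-dioxolan-2-yl)ethyl]cyclohexane-1-carboxylate | CC1(CC[C@H]2[C@](C)(/C=C/C(=O)OC)[C@@H](O[Si](C)(C)C(C)(C)C)CC[C@@]2(C)C(=O)OC)OCCO1 | intermediate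
19 | methyl (1R,2S,3S,4S)-4-[(tert-butyldimethylsilyl)oxy]-3-[(1E)-3-methoxy-3-oxoprop-1-en-1-yl]-1,3-dimethyl-2-(3-oxobutyl)cyclohexane-1-carboxylate | CC(=O)CC[C@H]1[C@](C)(/C=C/C(=O)OC)[C@@H](O[Si](C)(C)C(C)(C)C)CC[C@@]1(C)C(=O)OC | intermediate
20 | methyl (1R,4S,4aR,5S,6S,8aS)-4-[(tert-butyldimethylsilyl)oxy]-6-hydroxy-5-(2-methoxy-2-oxoethyl)-1,4a,6-trimethyldecahydronaphthalene-1-carboxylate | COC(=O)C[C@@H]1[C@@](C)(O)CC[C@H]2[C@@]1(C)[C@@H](O[Si](C)(C)C(C)(C)C)CC[C@@]2(C)C(=O)OC | intermediate
21 | chlorosulfite ester of 20 (C8–O–S(O)Cl) | COC(=O)C[C@@H]1[C@@](C)(OS(Cl)=O)CC[C@H]2[C@@]1(C)[C@@H](O[Si](C)(C)C(C)(C)C)CC[C@@]2(C)C(=O)OC | intermediate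
22 | methyl (1R,4S,4aS,5R,8aS)-4-[(tert-butyldimethylsilyl)oxy]-5-(2-methoxy-2-oxoethyl)-1,4a-dimethyl-6-methylidenedecahydronaphthalene-1-carboxylate | COC(=O)C[C@@H]1C(=C)CC[C@H]2[C@@]1(C)[C@@H](O[Si](C)(C)C(C)(C)C)CC[C@@]2(C)C(=O)OC | intermediate
23 | methyl (1R,4S,4aS,5R,8aS)-4-[(tert-butyldimethylsilyl)oxy]-1,4a-dimethyl-6-methylidene-5-(2-oxoethyl)decahydronaphthalene-1-carboxylate | O=CC[C@@H]1C(=C)CC[C@H]2[C@@]1(C)[C@@H](O[Si](C)(C)C(C)(C)C)CC[C@@]2(C)C(=O)OC | intermediate
24 | methyl (1R,4S,4aS,5R,8aS)-4-[(tert-butyldimethylsilyl)oxy]-1,4a-dimethyl-5-[(2E)-3-methyl-4-oxobut-2-en-1-yl]-6-methylidenedecahydronaphthalene-1-carboxylate | O=C/C(C)=C/C[C@@H]1C(=C)CC[C@H]2[C@@]1(C)[C@@H](O[Si](C)(C)C(C)(C)C)CC[C@@]2(C)C(=O)OC | intermediate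
25 | methyl (1R,4S,4aS,5R,8aS)-4-[(tert-butyldimethylsilyl)oxy]-1,4a-dimethyl-6-methylidene-5-[(2E)-3-methylpenta-2,4-dien-1-yl]decahydronaphthalene-1-carboxylate | C=C/C(C)=C/C[C@@H]1C(=C)CC[C@H]2[C@@]1(C)[C@@H](O[Si](C)(C)C(C)(C)C)CC[C@@]2(C)C(=O)OC | intermediate
26 | methyl (1R,4S,4aS,5R,8aS)-4-hydroxy-1,4a-dimethyl-6-methylidene-5-[(2E)-3-methylpenta-2,4-dien-1-yl]decahydronaphthalene-1-carboxylate | C=C/C(C)=C/C[C@@H]1C(=C)CC[C@H]2[C@@]1(C)[C@@H](O)CC[C@@]2(C)C(=O)OC | intermediate
27 | methyl (1R,4S,4aS,5R,8aS)-4-(acetyloxy)-1,4a-dimethyl-6-methylidene-5-[(2E)-3-methylpenta-2,4-dien-1-yl]decahydronaphthalene-1-carboxylate (CNP0235031.1; 1S,4R,5S,9R,10S in labdane numbering) | C=C/C(C)=C/C[C@@H]1C(=C)CC[C@H]2[C@@]1(C)[C@@H](OC(C)=O)CC[C@@]2(C)C(=O)OC | target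

## Step count and least certain steps

Total: 19 steps. Longest linear sequence: 18 steps (steps 1, 2 and 4–19 from methyl benzoate 1); step 3 is a one-step branch that prepares the Grignard reagent 6.

**Step 13, the key step.** Three processes may spoil it:
- reduction of the enoate double bond or of the ketone without C–C bond formation;
- erosion of C9 selectivity, because the pseudo-equatorial C11 must pass the equatorial C1 silyloxy group;
- erosion of C8 selectivity through the developing syn-axial C17/C20 interaction, followed by lactonisation of the γ-hydroxy ester. The C8 outcome affects only the regiochemistry of step 14, not the target's stereochemistry.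

The fallback generates the same C8 radical by hydrogen-atom transfer instead of electron transfer. It sets out from 19, which TMSOTf/Et3N would convert into the trimethylsilyl enol ether of the methyl ketone F1 (the terminal regioisomer converges on the same radical). Fe(acac)3 and PhSiH3 in EtOH/ethylene glycol at 60 °C would then add a hydrogen atom to the enol ether and give the neutral tertiary α-silyloxy radical at C8, which adds 6-exo to C9 of the enoate to give the cyclised trimethylsilyl ether F2. K2CO3 in MeOH would cleave the tertiary silyl ether and return to the route at 20.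

**Step 4.** The alkyl group may be delivered syn to the methyl instead of syn to the ester, because the steric difference between the two C4 substituents is small. Enantioselectivity may also fall, because the β-carbon is neopentyl and the Grignard reagent carries a Lewis basic ketal, and uncatalysed 1,2-addition to the dienone carbonyl may compete with the copper-mediated pathway. The fallback replaces the ester by a nitrile, which is linear and much smaller than methyl, so the methyl group becomes the unambiguous blocking group. It sets out from 3, which Me2AlNH2 in hot xylene would convert into 1-methylcyclohexa-2,5-diene-1-carbonitrile F3. Oxidation as in step 2 would give the cyano dienone F4, and conjugate addition of 6 as in step 4 would give the cyano enone F5. Neutral hydration with [PtH(PMe2OH)(PMe2O)2H] would give the primary amide F6, and Me2NCH(OMe)2 in MeOH would convert the amide into the methyl ester, returning to the route at 8.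

**Step 6.** Enolisation of the hindered tertiary α′-C–H may be incomplete, formaldehyde may be lost again by retro-aldol cleavage, and so small an electrophile may discriminate poorly between the faces. The fallback uses an irreversible alkylation. It sets out from 10, whose dienolate 11 would be alkylated with benzyl chloromethyl ether to give the benzyloxymethyl enone F7. H2 over Pd(OH)2/C would then remove the benzyl group and saturate the C2=C3 double bond in one operation, returning to the route at 13 and bypassing 12.

**Step 14.** Ring protons at C7 or C9 may be lost in competition with the methyl protons, giving endocyclic alkenes, and the γ-hydroxy ester may lactonise under the acidic by-products. The fallback is a thermal syn-elimination. It sets out from 20, which AcCl and N,N-dimethylaniline would convert into the tertiary acetate F8. Heating in 2,4,6-collidine at about 170 °C would eliminate by a cyclic syn pathway that statistically favours the three methyl hydrogens, returning to the route at 22.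

**Step 15.** The aldehyde may be reduced on to the primary alcohol, the C19 ester may be partly attacked, and the aluminium Lewis acid may promote cyclisation of the aldehyde onto the exocyclic alkene during work-up. The fallback sets out from 22, which i-PrMgCl and MeNHOMe·HCl at −20 °C would convert, at the unhindered ester only, into the N-methoxy-N-methylamide F9. Reduction with i-Bu2AlH at −78 °C stops at a chelated tetrahedral intermediate that cannot be over-reduced, and work-up returns to the route at 23.

## Further compounds

F1 | step 13 | methyl (1R,2S,3S,4S)-4-[(tert-butyldimethylsilyl)oxy]-3-[(1E)-3-methoxy-3-oxoprop-1-en-1-yl]-1,3-dimethyl-2-[(2Z)-3-(trimethylsilyloxy)but-2-en-1-yl]cyclohexane-1-carboxylate | C/C(O[Si](C)(C)C)=C/C[C@H]1[C@](C)(/C=C/C(=O)OC)[C@@H](O[Si](C)(C)C(C)(C)C)CC[C@@]1(C)C(=O)OC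
F2 | step 13 | methyl (1R,4S,4aR,5S,6S,8aS)-4-[(tert-butyldimethylsilyl)oxy]-5-(2-methoxy-2-oxoethyl)-1,4a,6-trimethyl-6-(trimethylsilyloxy)decahydronaphthalene-1-carboxylate | COC(=O)C[C@@H]1[C@@](C)(O[Si](C)(C)C)CC[C@H]2[C@@]1(C)[C@@H](O[Si](C)(C)C(C)(C)C)CC[C@@]2(C)C(=O)OC
F3 | step 4 | 1-methylcyclohexa-2,5-diene-1-carbonitrile | CC1(C#N)C=CCC=C1
F4 | step 4 | 1-methyl-4-oxocyclohexa-2,5-diene-1-carbonitrile | CC1(C#N)C=CC(=O)C=C1
F5 | step 4 | (1S,6S)-1-methyl-6-[2-(2-methyl-1,3-dioxolan-2-yl)ethyl]-4-oxocyclohex-2-ene-1-carbonitrile | CC1(CC[C@H]2CC(=O)C=C[C@@]2(C)C#N)OCCO1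
F6 | step 4 | (1S,6S)-1-methyl-6-[2-(2-methyl-1,3-dioxolan-2-yl)ethyl]-4-oxocyclohex-2-ene-1-carboxamide | CC1(CC[C@H]2CC(=O)C=C[C@@]2(C)C(N)=O)OCCO1
F7 | step 6 | methyl (1R,5R,6S)-5-[(benzyloxy)methyl]-1,5-dimethyl-6-[2-(2-methyl-1,3-dioxolan-2-yl)ethyl]-4-oxocyclohex-2-ene-1-carboxylate | CC1(CC[C@H]2[C@](C)(COCc3ccccc3)C(=O)C=C[C@@]2(C)C(=O)OC)OCCO1
F8 | step 14 | methyl (1R,4S,4aR,5S,6S,8aS)-6-(acetyloxy)-4-[(tert-butyldimethylsilyl)oxy]-5-(2-methoxy-2-oxoethyl)-1,4a,6-trimethyldecahydronaphthalene-1-carboxylate | COC(=O)C[C@@H]1[C@@](C)(OC(C)=O)CC[C@H]2[C@@]1(C)[C@@H](O[Si](C)(C)C(C)(C)C)CC[C@@]2(C)C(=O)OC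
F9 | step 15 | methyl (1R,4S,4aS,5R,8aS)-4-[(tert-butyldimethylsilyl)oxy]-5-{2-[methoxy(methyl)amino]-2-oxoethyl}-1,4a-dimethyl-6-methylidenedecahydronaphthalene-1-carboxylate | CON(C)C(=O)C[C@@H]1C(=C)CC[C@H]2[C@@]1(C)[C@@H](O[Si](C)(C)C(C)(C)C)CC[C@@]2(C)C(=O)OC
A1 | alternative 1 | (6Z)-3-[(tert-butyldimethylsilyl)oxy]-1-methyl-7-[(trimethylsilyl)methyl]-11-oxabicyclo[8.1.0]undec-6-ene (trans epoxide, configuration as in the SMILES) | C[C@]12C[C@@H](O[Si](C)(C)C(C)(C)C)CC/C=C(\C[Si](C)(C)C)CC[C@@H]1O2
A2 | alternative 1 | trans-fused 7-[(tert-butyldimethylsilyl)oxy]-8a-methyl-4-methylidenedecahydronaphthalen-1-ol (configuration as in the SMILES) | C1[C@@H](O[Si](C)(C)C(C)(C)C)CC[C@H]2[C@@]1(C)[C@@H](O)CCC2=C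
A3 | alternative 2 | (bromomethyl)dimethylsilyl ether of the C1 alcohol of the C5=C10 octalin carrying the C8 dioxolane and the C4 methyl and methoxycarbonyl groups (configuration as in the SMILES) | BrC[Si](C)(C)O[C@H]1CC[C@@](C)(C(=O)OC)C2=C1CC1(OCCO1)CC2
A4 | alternative 2 | trans-decalin with a dimethylsiloxane ring bridging the C1 oxygen and C20, C8 dioxolane and C4 methyl and methoxycarbonyl groups (configuration as in the SMILES) | C1C2(OCCO2)CC[C@H]3[C@]14C[Si](C)(C)O[C@H]4CC[C@@]3(C)C(=O)OC
A5 | alternative 3 | (5S)-3-methyl-5-{[(1S,2R,5S)-5-methyl-2-(propan-2-yl)cyclohexyl]oxy}furan-2(5H)-one | O=C1O[C@H](O[C@H]2C[C@@H](C)CC[C@@H]2C(C)C)C=C1C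
A6 | alternative 3 | trimethyl{[(3Z)-penta-1,3-dien-3-yl]oxy}silane | C/C=C(\O[Si](C)(C)C)C=C
A7 | alternative 3 | cis-fused menthyl lactone acetal of the ring A trimethylsilyl enol ether (configuration as in the SMILES) | C[C@H]1C(O[Si](C)(C)C)=CC[C@@]2(C)C(=O)O[C@H](O[C@H]3C[C@@H](C)CC[C@@H]3C(C)C)[C@@H]12
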